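Take a neighbour flask with less partner as the starting point, and ask how far this charge lifts each product.

    partner + left-handed substrate → left-handed product (k1 = 2.0 L mol⁻¹ s⁻¹)
    partner + right-handed substrate → right-handed product (k2 = 0.83 L mol⁻¹ s⁻¹)
    left-handed substrate ⇌ achiral form (K3 = 0.77, k3 = 0.12 s⁻¹)
    right-handed substrate ⇌ achiral form (K3 = 0.77, k3 = 0.12 s⁻¹)
    achiral form → waste (k5 = 0.037 s⁻¹)
    left-handed product ⇌ right-handed product (k6 = 0.16 s⁻¹)
    partner → decomposition product (k7 = 3.0 × 10⁻⁴ s⁻¹)

left-handed substrate 0.25 M; partner 0.625 M; right-handed substrate 0.25 M; time 10 min

- partner is single-handed; left-handed substrate and right-handed substrate are mirror images of each other, charged as a racemate, each of them at the stated concentration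
- run time (flask): 10 min
- the handed part of partner does not stay in what it makes, so the products of the two hands are mirror images too

* how much left-handed product there is at 10 min, in percent of the left-handed substrate and right-handed substrate together charged
* how much right-handed product there is at 10 min, in percent of the left-handed substrate and right-handed substrate together charged

Begin with a ceiling. Each coupling spends one partner, and the two products interconvert with a relaxation half-life of 2.17 s, shorter than 10 min, so count on equal products. Define the partner ceiling as c(partner) shared equally over both products, in percent of the substrates charged: 62.5 %. The substrates' own ceiling per product is 50.0 %, lower. So take the substrates as the limiting reagent, and subtract what leaks to waste.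

Now reckon the leak. Substrate enters the achiral form at 0.12 s⁻¹; that form returns to each hand at 0.156 s⁻¹ and goes on to waste at 0.037 s⁻¹. Hold the two substrates equal and c(achiral form) steady. Waste then runs against coupling as 1.44 % at the charged c(partner), which leaves 49.3 % per product.

One weak link is that held partner. Its concentration falls towards the excess, 0.125 M, and the ratio grows as it falls. Integrate over the coupling: the loss becomes 2.90 % of the charge. Commit to 48.6 % per product.

The forecast puts 47 % of left-handed product and 47 % of right-handed product, lower than my figure, holding that “any handedness is erased” and that the rest splits equally.

The flask gives 48.4 % of left-handed product and 48.4 % of right-handed product, with 3.18 % as waste. Carry the partner ceiling to the neighbour charged with 0.38 M of partner. There it is 38.0 %, below the substrates' ceiling, so the reckoning puts each product at that figure. That neighbour ends with partner at 0 %, waste at 24.0 %, and right-handed product at 38.0 %.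

(The numbers stand for no real mixture, and the outcome is calculated.)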